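The synthesis rests on cutting C5–C6 and O7–C8 of ring B (numbering: C1 bridgehead CH, C2 guaiacyl CH, O3, C4H2, C5 bridgehead C–OH, C6 syringyl CH, O7, C8H2; ring A = C1–C2–O3–C4–C5, ring B = C5–C6–O7–C8–C1). Carbons C4, C5, C1 and C8 map onto the four carbons of L-malic acid, whose hydroxyl becomes the OH on C5, the bridgehead shared by rings A and B. In one operation the key step replaces the carbinol hydrogen by the syringyl-bearing carbon with retention and closes ring B as a γ-lactone. Its precursor is the cis pivalaldehyde acetal of malic acid, a dioxolanone with a free acetic acid arm, used as its dilithium salt.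

Key step: step 3

Remark: C2 and C6 are benzylic ether carbons whose C–O bonds are re-formed in step 7, so they are treated as correctable. C1 and C5 cannot be corrected and are fixed by substrate control in steps 3 and 5.

Step 1
Reactants: 1 L-malic acid, (S)-2-hydroxybutanedioic acid; 2 pivalaldehyde, 2,2-dimethylpropanal
Product: 3 (2S,4S)-2-tert-butyl-5-oxo-1,3-dioxolane-4-acetic acid (cis: tert-butyl and CH2CO2H on the same face)
Conditions: 2 (1.3 equiv), TsOH·H2O (cat.), H2SO4 (cat.), pentane, reflux, Dean–Stark; recrystallisation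
Reagents that add atoms: none
Why: Acid-catalysed acetalisation of the α-hydroxy acid unit to a 1,3-dioxolan-4-one under thermodynamic control, in which the new acetal centre should take the cis arrangement and crystallisation should remove the minor trans isomer.

Step 2
Reactants: 4 syringaldehyde, 4-hydroxy-3,5-dimethoxybenzaldehyde
Product: 5 4-(tert-butyldimethylsilyloxy)-3,5-dimethoxybenzaldehyde
Conditions: TBSCl (1.2 equiv), imidazole (2.5 equiv), DMF, rt
Reagents that add atoms: tert-butyldimethylsilyl chloride, CC(C)(C)[Si](C)(C)Cl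
Why: Imidazole-promoted silylation of the phenol (substitution at silicon) masks the acidic OH before the enolate chemistry; no stereocentre is involved.

Step 3
Reactants: 3 (2S,4S)-2-tert-butyl-5-oxo-1,3-dioxolane-4-acetic acid; 5 4-(tert-butyldimethylsilyloxy)-3,5-dimethoxybenzaldehyde
Product: 7 (2S,5R,6R)-2-tert-butyl-6-[4-(tert-butyldimethylsilyloxy)-3,5-dimethoxyphenyl]-1,3,7-trioxaspiro[4.4]nonane-4,8-dione (aryl cis to the dioxolanone ring oxygen on the spiro carbon, lactone CH2 cis to tert-butyl), via hydroxy acid 6 (not isolated)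
Conditions: LiN(SiMe3)2 (2.1 equiv), THF, −78 °C; 5, −78 °C; AcOH; then TsOH·H2O (cat.), CH2Cl2, rt
Reagents that add atoms: none
Why: Two equivalents of lithium amide give the carboxylate and then the planar dioxolanone enolate at C5, which adds to the aldehyde carbon of 5 (bond C5–C6) through a lithium-bridged chair, and after protonation the C6 hydroxyl of 6 acylates on the C8 carboxyl with loss of water (bond O7–C8). The closest known reaction type is the aldol addition of dioxolanone enolates of α-hydroxy acids with self-regeneration of the stereocentre, joined to an ordinary γ-hydroxy acid lactonisation. Ring B closes as a γ-lactone by 5-exo-trig attack of O7 on the carboxyl carbon, favoured by the quaternary C5. C5 is controlled by the acetal tert-butyl group, which shields the face cis to it so that the aldehyde takes the place of the hydrogen (net retention), and C6 by the chair transition state with the aryl group equatorial, which puts the aryl cis to the dioxolanone ring oxygen in 7. The step needs site selectivity, secured by the carboxylate charge that protects the neighbouring CH2 from deprotonation, and face selectivity at C5, secured by the tert-butyl group, whereas C6 need not be pure because it is re-set in step 7. Holding the dianion at −78 °C and quenching cold guards against loss of pivalaldehyde from the enolate and against retro-aldol cleavage.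

Step 4
Reactants: 8 vanillin, 4-hydroxy-3-methoxybenzaldehyde
Product: 9 4-(tert-butyldimethylsilyloxy)-3-methoxybenzaldehyde
Conditions: TBSCl (1.2 equiv), imidazole (2.5 equiv), DMF, rt
Reagents that add atoms: tert-butyldimethylsilyl chloride, CC(C)(C)[Si](C)(C)Cl
Why: Imidazole-promoted silylation of the phenol (substitution at silicon), as in step 2; no stereocentre is involved.

Step 5
Reactants: 7 spiro dioxolanone γ-lactone; 9 4-(tert-butyldimethylsilyloxy)-3-methoxybenzaldehyde
Product: 11 (1R,2S,5R,6R)-5-hydroxy-2-[4-(tert-butyldimethylsilyloxy)-3-methoxyphenyl]-6-[4-(tert-butyldimethylsilyloxy)-3,5-dimethoxyphenyl]-3,7-dioxabicyclo[3.3.0]octane-4,8-dione (numbering of the overview; cis-fused, both aryl groups exo), via lactone aldol adduct 10 (not isolated)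
Conditions: LiN(SiMe3)2 (1.05 equiv), THF, −78 °C, 20 min; 9, −78 → 0 °C; AcOH
Reagents that add atoms: none
Why: Lactone enolate aldol addition at C1 followed by alkoxide translactonisation: the aldehyde should enter anti to the C6 aryl group and the C5–O bond, and the C2 alkoxide of 10 then acylates on the activated dioxolanone carbonyl C4 (5-exo-trig, pivalaldehyde expelled), a closure open only to the isomer with C2 and C4 cis on ring B, so a reversible aldol addition should drain into 11 with C1 fixed, while the exo aryl at C2 is expected but not required.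

Step 6
Reactants: 11 hydroxy bis-lactone
Product: 12 (1R,2S,3R,4S)-2,3-bis(hydroxymethyl)-1-[4-(tert-butyldimethylsilyloxy)-3,5-dimethoxyphenyl]-4-[4-(tert-butyldimethylsilyloxy)-3-methoxyphenyl]butane-1,2,4-triol (the pentaol with free OH on C2, C4, C5, C6 and C8)
Conditions: LiAlH4 (4 equiv), THF, 0 °C; Fieser work-up
Reagents that add atoms: none
Why: Hydride reduction of both γ-lactones to diols, the classical dilactone-to-polyol reduction of furofuran lignan chemistry, touches no stereocentre and should leave the aryl silyl ethers intact at 0 °C.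

Step 7
Reactants: 12 pentaol bis-silyl ether
Product: 13 (1R,2S,5S,6R)-2-[4-(tert-butyldimethylsilyloxy)-3-methoxyphenyl]-6-[4-(tert-butyldimethylsilyloxy)-3,5-dimethoxyphenyl]-3,7-dioxabicyclo[3.3.0]octan-5-ol (bis-silyl ether of the target)
Conditions: CSA (0.2 equiv), CH2Cl2, 0 °C → rt
Reagents that add atoms: none
Why: Acid-catalysed cyclodehydration (SN1 etherification) through para-silyloxybenzyl cations at C2 and C6, each captured 5-exo-trig by the primary hydroxyl on C4 or C8 to form rings A and B; the ring fusion is necessarily cis from C1 and C5, and each aryl group should settle exo, trans to the neighbouring ring carbon, which re-sets C2 and C6.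

Step 8
Reactants: 13 bis-silyl ether of the target
Product: 14 fraxiresinol, (1R,2S,5S,6R)-2-(4-hydroxy-3-methoxyphenyl)-6-(4-hydroxy-3,5-dimethoxyphenyl)-3,7-dioxabicyclo[3.3.0]octan-5-ol
Conditions: Bu4NF (2.4 equiv), AcOH (2.4 equiv), THF, 0 °C
Reagents that add atoms: none
Why: Fluoride-induced cleavage of the two aryl silyl ethers (desilylation through Si–F bond formation), buffered with acetic acid so that free phenolates cannot open the benzylic ethers through quinone methides; no stereocentre is affected.

Compound list
1 | L-malic acid, (S)-2-hydroxybutanedioic acid | O[C@@H](CC(=O)O)C(=O)O | starting material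
2 | pivalaldehyde | CC(C)(C)C=O | starting material
3 | (2S,4S)-2-tert-butyl-5-oxo-1,3-dioxolane-4-acetic acid | OC(=O)C[C@@H]1O[C@H](C(C)(C)C)OC1=O | intermediate
4 | syringaldehyde | COc1cc(C=O)cc(OC)c1O | starting material
5 | 4-(tert-butyldimethylsilyloxy)-3,5-dimethoxybenzaldehyde | COc1cc(C=O)cc(OC)c1O[Si](C)(C)C(C)(C)C | intermediate
6 | 2-[(2S,4R)-2-tert-butyl-4-{(R)-[4-(tert-butyldimethylsilyloxy)-3,5-dimethoxyphenyl](hydroxy)methyl}-5-oxo-1,3-dioxolan-4-yl]acetic acid | OC(=O)C[C@@]1(O[C@H](C(C)(C)C)OC1=O)[C@H](O)c1cc(OC)c(O[Si](C)(C)C(C)(C)C)c(OC)c1 | intermediate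
7 | (2S,5R,6R)-2-tert-butyl-6-[4-(tert-butyldimethylsilyloxy)-3,5-dimethoxyphenyl]-1,3,7-trioxaspiro[4.4]nonane-4,8-dione | O=C1C[C@@]2(O[C@H](C(C)(C)C)OC2=O)[C@@H](c2cc(OC)c(O[Si](C)(C)C(C)(C)C)c(OC)c2)O1 | intermediate
8 | vanillin | COc1cc(C=O)ccc1O | starting material
9 | 4-(tert-butyldimethylsilyloxy)-3-methoxybenzaldehyde | COc1cc(C=O)ccc1O[Si](C)(C)C(C)(C)C | intermediate
10 | (2S,5R,6R,9R)-2-tert-butyl-9-{(S)-[4-(tert-butyldimethylsilyloxy)-3-methoxyphenyl](hydroxy)methyl}-6-[4-(tert-butyldimethylsilyloxy)-3,5-dimethoxyphenyl]-1,3,7-trioxaspiro[4.4]nonane-4,8-dione | O=C1[C@H]([C@H](O)c3ccc(O[Si](C)(C)C(C)(C)C)c(OC)c3)[C@@]2(O[C@H](C(C)(C)C)OC2=O)[C@@H](c2cc(OC)c(O[Si](C)(C)C(C)(C)C)c(OC)c2)O1 | intermediate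
11 | (1R,2S,5R,6R)-5-hydroxy-2-[4-(tert-butyldimethylsilyloxy)-3-methoxyphenyl]-6-[4-(tert-butyldimethylsilyloxy)-3,5-dimethoxyphenyl]-3,7-dioxabicyclo[3.3.0]octane-4,8-dione | COc1cc([C@H]2OC(=O)[C@]3(O)[C@@H](c4cc(OC)c(O[Si](C)(C)C(C)(C)C)c(OC)c4)OC(=O)[C@H]23)ccc1O[Si](C)(C)C(C)(C)C | intermediate
12 | (1R,2S,3R,4S)-2,3-bis(hydroxymethyl)-1-[4-(tert-butyldimethylsilyloxy)-3,5-dimethoxyphenyl]-4-[4-(tert-butyldimethylsilyloxy)-3-methoxyphenyl]butane-1,2,4-triol | OC[C@](O)([C@H](O)c1cc(OC)c(O[Si](C)(C)C(C)(C)C)c(OC)c1)[C@H](CO)[C@H](O)c1ccc(O[Si](C)(C)C(C)(C)C)c(OC)c1 | intermediate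
13 | (1R,2S,5S,6R)-2-[4-(tert-butyldimethylsilyloxy)-3-methoxyphenyl]-6-[4-(tert-butyldimethylsilyloxy)-3,5-dimethoxyphenyl]-3,7-dioxabicyclo[3.3.0]octan-5-ol | COc1cc([C@H]2OC[C@]3(O)[C@@H](c4cc(OC)c(O[Si](C)(C)C(C)(C)C)c(OC)c4)OC[C@H]23)ccc1O[Si](C)(C)C(C)(C)C | intermediate
14 | fraxiresinol | COc1cc([C@H]2OC[C@]3(O)[C@@H](c4cc(OC)c(O)c(OC)c4)OC[C@H]23)ccc1O | target

Total step count: 8.
Longest linear sequence: 6 steps (steps 1, 3, 5, 6, 7 and 8, from L-malic acid).

Steps most likely to fail

Step 3. The dianion may fragment with loss of pivalaldehyde before it adds, the addition to the electron-rich aldehyde may be slow, and the aldolate may revert on warming. The fallback replaces the lithium aldol by a Lewis-acid aldol of a silyl ketene acetal. It sets out from 3, which is silylated twice with LiN(SiMe3)2 (2.1 equiv) and Me3SiCl in THF at −78 °C to give trimethylsilyl 2-[(2S)-2-tert-butyl-5-(trimethylsilyloxy)-1,3-dioxol-4-yl]acetate F1. This is combined with 5 and BF3·OEt2 in CH2Cl2 at −78 °C (Mukaiyama aldol, again anti to the tert-butyl group). Aqueous acidic work-up cleaves the silyl ester to hydroxy acid 6, which lactonises under the acid catalysis of step 3, and the route is rejoined at 7.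

Step 5. The lactone enolate carries the acetal oxygen on C5 in the β-position and may expel it (ring opening to a butenolide), or the aldehyde may enter on the wrong face of C1. Incomplete translactonisation is harmless, since 10 and 11 give the same pentaol in step 6. The fallback removes the leaving group before the enolate is made. It sets out from 7, whose dioxolanone is opened with K2CO3 in MeOH at 0 °C to methyl (2R,3R)-2-[4-(tert-butyldimethylsilyloxy)-3,5-dimethoxyphenyl]-3-hydroxy-5-oxooxolane-3-carboxylate F2. Two equivalents of LiN(iPr)2 in THF at −78 °C then give the alkoxide–enolate dianion (Fráter–Seebach type), which cannot eliminate and should add 9 anti to the alkoxide. On warming, the C2 alkoxide lactonises onto the methyl ester and the route is rejoined at 11.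

Step 7. Ionisation at C6 may be slow, because the hindered syringyl silyl ether is a weaker donor and C5 carries oxygen. The C6 cation may also be captured by the guaiacyl ring (Friedel–Crafts closure to an aryltetralin), or a ring may close with an endo aryl group. The fallback activates the primary carbons instead of the benzylic ones. It sets out from 12, which with MsCl (2.1 equiv) in pyridine at 0 °C → rt should be sulfonylated selectively at the two primary hydroxyls to give the C4,C8-bis(methanesulfonate) of pentaol 12 F3. The benzylic hydroxyls then displace the sulfonates (two 5-exo-tet SN2 closures) with retention at C2 and C6, which presumes these centres are as drawn in 12, and the route is rejoined at 13.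

Further compounds
F1 | step 3 | trimethylsilyl 2-[(2S)-2-tert-butyl-5-(trimethylsilyloxy)-1,3-dioxol-4-yl]acetate | C[Si](C)(C)OC(=O)CC1=C(O[Si](C)(C)C)O[C@@H](C(C)(C)C)O1
F2 | step 5 | methyl (2R,3R)-2-[4-(tert-butyldimethylsilyloxy)-3,5-dimethoxyphenyl]-3-hydroxy-5-oxooxolane-3-carboxylate | O=C1C[C@](O)(C(=O)OC)[C@@H](c2cc(OC)c(O[Si](C)(C)C(C)(C)C)c(OC)c2)O1
F3 | step 7 | C4,C8-bis(methanesulfonate) of pentaol 12 | CS(=O)(=O)OC[C@](O)([C@H](O)c1cc(OC)c(O[Si](C)(C)C(C)(C)C)c(OC)c1)[C@H](COS(C)(=O)=O)[C@H](O)c1ccc(O[Si](C)(C)C(C)(C)C)c(OC)c1
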